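**Retrosynthetic overview**

1. Locants: unit 1 consists of ring A (phloroglucinol ring), ring C (O1, C2, C3, C4, C4a, C8a) and ring B (4-methoxyphenyl on C2). Unit 2 consists of ring D, ring F (O1'', C2'', C3'', C4'', C4a'', C8a'') and ring E (4-hydroxyphenyl on C2'').
2. Enabling feature: the 1,4-diketone C4(=O)–C3–C3''–C4''(=O) spans the bond between rings C and F. Each carbonyl carbon sits ortho to the aryl ether oxygen (O1 on ring A, O1'' on ring D) that holds the neighbouring carbinol carbon (C2, C2''). The chain C2–C3–C3''–C2'' is therefore a but-2-yne-1,4-diol whose two 2-formylaryl ethers have added across the triple bond, and the benzyl-protected target is an isomer of that open-chain dialdehyde.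
3. Key disconnections: C4''–C3'' (ring F, intramolecular Stetter reaction with protonation at C3) and C4–C3 (ring C, carbene-catalysed alkyne hydroacylation). Both bonds are made in one flask from an alkyne that carries only C2 and C2'' as stereocentres.
4. That alkyne comes from one phenol used twice (Mitsunobu etherification with inversion), ethynyltrimethylsilane and two benzaldehydes (two catalytic asymmetric alkynylations).
5. Ring order: rings A, B, D and E are bought. Ring C closes first and becomes the 2,3-cis unit; ring F closes last and becomes the 2,3-trans unit. A temporary dioxolane on the ring D formyl group enforces this order and leaves in the same step, and the five benzyl ethers leave at the end.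

Key step: step 7

Assumption: the sense of induction of the ProPhenol ligand is not taken for granted. Each antipode is named by the carbinol it has to give, and the two antipodes of steps 2 and 5 are exchanged if the usual model points the other way.

**Step 1**
Reactants: 1 2,4,6-trihydroxybenzaldehyde
Product: 2 2,4-bis(benzyloxy)-6-hydroxybenzaldehyde
Conditions: BnBr (2.05 equiv), K2CO3, DMF, 23 °C
Reagents that add atoms: benzyl bromide, BrCc1ccccc1
Why: Williamson etherification: the 4-hydroxyl and one of the two equivalent ortho hydroxyls are alkylated, while the last ortho hydroxyl, tied to the formyl oxygen by a strong hydrogen bond, is the least nucleophilic and should stay free.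

**Step 2**
Reactants: 3 4-(benzyloxy)benzaldehyde; 4 ethynyltrimethylsilane
Product: 5 (1R)-1-[4-(benzyloxy)phenyl]-3-(trimethylsilyl)prop-2-yn-1-ol
Conditions: Me2Zn, ProPhenol ligand (antipode that gives the R carbinol, 10 mol %), Ph3P=O (20 mol %), toluene, 0 °C
Reagents that add atoms: none
Why: Catalytic asymmetric alkynylation of an aromatic aldehyde by the alkynylzinc formed from 4 and Me2Zn; the chiral ligand shields one face of the bound aldehyde and sets the carbinol centre as R, the mirror image of what C2'' needs because step 3 inverts it.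

**Step 3**
Reactants: 5 (1R)-1-[4-(benzyloxy)phenyl]-3-(trimethylsilyl)prop-2-yn-1-ol; 2 2,4-bis(benzyloxy)-6-hydroxybenzaldehyde
Product: 6 2,4-bis(benzyloxy)-6-{[(1S)-1-[4-(benzyloxy)phenyl]-3-(trimethylsilyl)prop-2-yn-1-yl]oxy}benzaldehyde
Conditions: PPh3, DIAD, toluene, −20 to 0 °C
Reagents that add atoms: none
Why: Mitsunobu etherification: the acidic chelated phenol 2 displaces the oxyphosphonium group in an SN2 reaction, so the centre is inverted and has the spatial arrangement of C2'' in the target (descriptor S here).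

**Step 4**
Reactants: 6 2,4-bis(benzyloxy)-6-{[(1S)-1-[4-(benzyloxy)phenyl]-3-(trimethylsilyl)prop-2-yn-1-yl]oxy}benzaldehyde
Product: 8 2-[2,4-bis(benzyloxy)-6-{[(1R)-1-[4-(benzyloxy)phenyl]prop-2-yn-1-yl]oxy}phenyl]-1,3-dioxolane, via silylated dioxolane 7 (not isolated)
Conditions: TMSOCH2CH2OTMS, TMSOTf (5 mol %), CH2Cl2, −78 °C; then K2CO3, MeOH, 0 to 23 °C
Reagents that add atoms: 1,2-bis(trimethylsilyloxy)ethane, C[Si](C)(C)OCCO[Si](C)(C)C
Why: Noyori acetalisation under aprotic conditions masks the ring D formyl group as a temporary dioxolane, and base-mediated protodesilylation in methanol then frees the alkyne terminus; the stereocentre is untouched (its descriptor changes to R only because ethynyl ranks below aryl).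

**Step 5**
Reactants: 8 2-[2,4-bis(benzyloxy)-6-{[(1R)-1-[4-(benzyloxy)phenyl]prop-2-yn-1-yl]oxy}phenyl]-1,3-dioxolane; 9 4-methoxybenzaldehyde
Product: 10 (1S,4S)-4-[3,5-bis(benzyloxy)-2-(1,3-dioxolan-2-yl)phenoxy]-4-[4-(benzyloxy)phenyl]-1-(4-methoxyphenyl)but-2-yn-1-ol
Conditions: Me2Zn, ProPhenol ligand (antipode that gives the S carbinol, 20 mol %), Ph3P=O, toluene, 0 °C; aq. NaHCO3 quench
Reagents that add atoms: none
Why: Second catalytic asymmetric alkynylation, now with the opposite ligand antipode; the catalyst alone decides the face of 9 because the existing centre lies across the linear alkyne, and the new carbinol centre is set as S, again the mirror image of what C2 needs.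

**Step 6**
Reactants: 10 (1S,4S)-4-[3,5-bis(benzyloxy)-2-(1,3-dioxolan-2-yl)phenoxy]-4-[4-(benzyloxy)phenyl]-1-(4-methoxyphenyl)but-2-yn-1-ol; 2 2,4-bis(benzyloxy)-6-hydroxybenzaldehyde
Product: 11 2,4-bis(benzyloxy)-6-{[(1R,4S)-4-[3,5-bis(benzyloxy)-2-(1,3-dioxolan-2-yl)phenoxy]-4-[4-(benzyloxy)phenyl]-1-(4-methoxyphenyl)but-2-yn-1-yl]oxy}benzaldehyde
Conditions: PPh3, DIAD, toluene, −20 to 0 °C
Reagents that add atoms: none
Why: Mitsunobu etherification with SN2 inversion at the carbinol carbon gives C2 in its final spatial arrangement (descriptor R here) and brings in ring A with a free formyl group, while the dioxolane and the benzyl ethers are inert to the neutral redox couple.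

**Step 7**
Reactants: 11 2,4-bis(benzyloxy)-6-{[(1R,4S)-4-[3,5-bis(benzyloxy)-2-(1,3-dioxolan-2-yl)phenoxy]-4-[4-(benzyloxy)phenyl]-1-(4-methoxyphenyl)but-2-yn-1-yl]oxy}benzaldehyde
Product: 14 (2S,3S)-5,7-bis(benzyloxy)-3-{(2R,3S)-5,7-bis(benzyloxy)-2-[4-(benzyloxy)phenyl]-4-oxochroman-3-yl}-2-(4-methoxyphenyl)chroman-4-one, via enone dioxolane 12 (not isolated), via enone aldehyde 13 (not isolated)
Conditions: 3-mesityl-4,5-dimethylthiazolium tetrafluoroborate (20 mol %), K2CO3 (20 mol %), THF, 70 °C; then CF3CO2H (1.2 equiv), H2O (20 equiv), 0 °C; then Et3N (2.5 equiv), 23 °C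
Reagents that add atoms: water, O
Why: Proposed new method: the thiazol-2-ylidene turns the only free formyl group (ring A) into its Breslow enaminol, which hands its carbon to C3 and its O–H proton to C3'' on the same side of the unactivated triple bond and so gives the E enone 12; mild acid then uncovers the ring D aldehyde (13), and the carbene, released again by Et3N, adds this second acyl anion equivalent to C3'', which has just become the β-carbon of an enone, before the C3 enolate is protonated and the catalyst leaves. The closest known reaction types are the carbene-catalysed hydroacylation of the alkyne in 2-(propargyloxy)benzaldehydes, its cascade with an intermolecular Stetter reaction, and the diastereoselective intramolecular Stetter reaction of trisubstituted acceptors; new are the delivery of two tethered acyl groups to the two carbons of one alkyne in one flask and the use of doubly ortho-oxygenated aldehydes. Ring C closes first in the 6-exo-dig mode (bond C4–C3) and ring F closes last in the 6-exo-trig mode (bond C4''–C3''). Allylic 1,3-strain across the E double bond holds the ring B aryl group axial on one face of ring C and turns C2''–H into the alkene plane, so that with the given C2'' configuration O1'' and its tethered enaminol stand on the opposite, open face: attack there sets C3'' (S, trans to the ring E aryl group), and proton delivery to C3 on the same open face, anti to the ring B aryl group, sets C3 (S) and with it the kinetic 2,3-cis relationship of unit 1. The step needs the ring A aldehyde to react before the ring D aldehyde, because the unit closed first becomes the cis one; the dioxolane on ring D secures this order, the six-atom tethers secure exo closure, and the triethylammonium trifluoroacetate buffer keeps the medium too weakly basic to re-enolise C3 or to open ring C by loss of the O1 aryloxide.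

**Step 8**
Reactants: 14 (2S,3S)-5,7-bis(benzyloxy)-3-{(2R,3S)-5,7-bis(benzyloxy)-2-[4-(benzyloxy)phenyl]-4-oxochroman-3-yl}-2-(4-methoxyphenyl)chroman-4-one
Product: 15 (2S,3S)-3-[(2R,3S)-5,7-dihydroxy-2-(4-hydroxyphenyl)-4-oxochroman-3-yl]-5,7-dihydroxy-2-(4-methoxyphenyl)chroman-4-one
Conditions: H2 (1 atm), 10 % Pd/C, EtOAc–MeOH, 23 °C
Reagents that add atoms: none
Why: Hydrogenolysis of the five benzyl ethers on Pd/C runs under neutral conditions, so neither enolisation at C3 or C3'' nor opening of rings C and F at C2 or C2'' can scramble the four stereocentres, and the methyl ether stays.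

**Compound list**

1 | 2,4,6-trihydroxybenzaldehyde | O=Cc1c(O)cc(O)cc1O | starting material
2 | 2,4-bis(benzyloxy)-6-hydroxybenzaldehyde | O=Cc1c(O)cc(OCc2ccccc2)cc1OCc1ccccc1 | intermediate
3 | 4-(benzyloxy)benzaldehyde | O=Cc1ccc(OCc2ccccc2)cc1 | starting material
4 | ethynyltrimethylsilane | C#C[Si](C)(C)C | starting material
5 | (1R)-1-[4-(benzyloxy)phenyl]-3-(trimethylsilyl)prop-2-yn-1-ol | C[Si](C)(C)C#C[C@H](O)c1ccc(OCc2ccccc2)cc1 | intermediate
6 | 2,4-bis(benzyloxy)-6-{[(1S)-1-[4-(benzyloxy)phenyl]-3-(trimethylsilyl)prop-2-yn-1-yl]oxy}benzaldehyde | C[Si](C)(C)C#C[C@@H](Oc1cc(OCc2ccccc2)cc(OCc2ccccc2)c1C=O)c1ccc(OCc2ccccc2)cc1 | intermediate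
7 | 2-[2,4-bis(benzyloxy)-6-{[(1S)-1-[4-(benzyloxy)phenyl]-3-(trimethylsilyl)prop-2-yn-1-yl]oxy}phenyl]-1,3-dioxolane | C[Si](C)(C)C#C[C@@H](Oc1cc(OCc2ccccc2)cc(OCc2ccccc2)c1C3OCCO3)c1ccc(OCc2ccccc2)cc1 | intermediate
8 | 2-[2,4-bis(benzyloxy)-6-{[(1R)-1-[4-(benzyloxy)phenyl]prop-2-yn-1-yl]oxy}phenyl]-1,3-dioxolane | C#C[C@@H](Oc1cc(OCc2ccccc2)cc(OCc2ccccc2)c1C3OCCO3)c1ccc(OCc2ccccc2)cc1 | intermediate
9 | 4-methoxybenzaldehyde | COc1ccc(C=O)cc1 | starting material
10 | (1S,4S)-4-[3,5-bis(benzyloxy)-2-(1,3-dioxolan-2-yl)phenoxy]-4-[4-(benzyloxy)phenyl]-1-(4-methoxyphenyl)but-2-yn-1-ol | COc1ccc([C@H](O)C#C[C@@H](Oc2cc(OCc3ccccc3)cc(OCc3ccccc3)c2C4OCCO4)c2ccc(OCc3ccccc3)cc2)cc1 | intermediate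
11 | 2,4-bis(benzyloxy)-6-{[(1R,4S)-4-[3,5-bis(benzyloxy)-2-(1,3-dioxolan-2-yl)phenoxy]-4-[4-(benzyloxy)phenyl]-1-(4-methoxyphenyl)but-2-yn-1-yl]oxy}benzaldehyde | COc1ccc([C@@H](Oc2cc(OCc3ccccc3)cc(OCc3ccccc3)c2C=O)C#C[C@@H](Oc2cc(OCc3ccccc3)cc(OCc3ccccc3)c2C4OCCO4)c2ccc(OCc3ccccc3)cc2)cc1 | intermediate
12 | (2R,3E)-5,7-bis(benzyloxy)-3-{(2R)-2-[3,5-bis(benzyloxy)-2-(1,3-dioxolan-2-yl)phenoxy]-2-[4-(benzyloxy)phenyl]ethylidene}-2-(4-methoxyphenyl)chroman-4-one | COc1ccc([C@H]2Oc3cc(OCc4ccccc4)cc(OCc4ccccc4)c3C(=O)/C2=C/[C@@H](Oc2cc(OCc3ccccc3)cc(OCc3ccccc3)c2C4OCCO4)c2ccc(OCc3ccccc3)cc2)cc1 | intermediate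
13 | 2,4-bis(benzyloxy)-6-{(1R,2E)-1-[4-(benzyloxy)phenyl]-2-[(2R)-5,7-bis(benzyloxy)-2-(4-methoxyphenyl)-4-oxochroman-3-ylidene]ethoxy}benzaldehyde | COc1ccc([C@H]2Oc3cc(OCc4ccccc4)cc(OCc4ccccc4)c3C(=O)/C2=C/[C@@H](Oc2cc(OCc3ccccc3)cc(OCc3ccccc3)c2C=O)c2ccc(OCc3ccccc3)cc2)cc1 | intermediate
14 | (2S,3S)-5,7-bis(benzyloxy)-3-{(2R,3S)-5,7-bis(benzyloxy)-2-[4-(benzyloxy)phenyl]-4-oxochroman-3-yl}-2-(4-methoxyphenyl)chroman-4-one | COc1ccc([C@H]2Oc3cc(OCc4ccccc4)cc(OCc4ccccc4)c3C(=O)[C@H]2[C@@H]2C(=O)c3c(OCc4ccccc4)cc(OCc4ccccc4)cc3O[C@H]2c2ccc(OCc3ccccc3)cc2)cc1 | intermediate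
15 | (2S,3S)-3-[(2R,3S)-5,7-dihydroxy-2-(4-hydroxyphenyl)-4-oxochroman-3-yl]-5,7-dihydroxy-2-(4-methoxyphenyl)chroman-4-one | COc1ccc([C@H]2Oc3cc(O)cc(O)c3C(=O)[C@H]2[C@@H]2C(=O)c3c(O)cc(O)cc3O[C@H]2c2ccc(O)cc2)cc1 | target

Total step count: 8
Longest linear sequence: 7 steps (steps 2 to 8, from 3 and 4 to 15)

**Steps most likely to fail**

**Step 7.** Four processes may interfere:
- The carbene may add slowly to formyl groups that carry two ortho oxygen substituents on very electron-rich rings.
- The propargylic centres may isomerise under base at 70 °C.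
- The C3 enolate may lose the O1 aryloxide, which opens ring C.
- C3 may re-enolise, which erodes the cis relationship.

The fallback sets out from 11 and comes back at 14. It closes the rings one at a time by metal-based and radical surrogates of hydroacylation, partly at another oxidation level. Hydrogen-mediated reductive cyclisation of the acetylenic aldehyde (Rh(cod)2OTf, BIPHEP, H2 1 atm, 1,2-dichloroethane) adds C4 and hydrogen to the same side of the alkyne and should give the exocyclic allylic alcohol F1 as either C4 epimer. MnO2 in CH2Cl2 oxidises it to 12. Aqueous oxalic acid in THF gives 13, which is now isolated. A radical-chain intramolecular hydroacylation (tert-dodecanethiol, 1,1'-azobis(cyclohexanecarbonitrile), toluene, reflux) then closes ring F: the nucleophilic acyl radical adds 6-exo to C3'', and the C3 radical takes its hydrogen atom on the face anti to the axial ring B aryl group under neutral conditions, which leads to 14.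

**Step 6.** The oxyphosphonium ion may ionise at a carbon stabilised by both the 4-methoxyphenyl and the alkynyl group, which would erode the inversion, and SN2' attack may lead towards an allenyl ether.

The fallback sets out from 8 and comes back at 11. It forms the oxygen–aryl bond instead of the oxygen–alkyl bond, so the C2–O bond is never broken. Compounds 8 and 9 are joined as in step 5 but with the other ligand antipode, to give the epimeric carbinol F2. Commercial 5-fluororesorcinol is dibenzylated (BnBr, K2CO3, DMF) to 1,3-bis(benzyloxy)-5-fluorobenzene F3. Vilsmeier–Haack formylation (POCl3, DMF) gives 2,4-bis(benzyloxy)-6-fluorobenzaldehyde F4. The potassium alkoxide of F2 (KN(SiMe3)2, THF, −40 °C) then displaces the fluoride ortho to the formyl group in an SNAr reaction with retention at C2, which gives 11.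

**Step 5.** The electron-rich aldehyde 9 may convert poorly with a bulky alkynylzinc, facial selectivity may be poor, and the dioxolane may be lost on the Lewis acidic zinc species.

The fallback sets out from 8 and comes back at 10. It sets the stereocentre by reduction instead of addition. The lithium acetylide of 8 (n-BuLi, THF, −78 °C) is acylated with N-methoxy-N-methyl-4-methoxybenzamide to give the ynone F5. A CBS reduction (oxazaborolidine antipode that gives the S carbinol, catecholborane, toluene, −78 °C) then gives 10.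

**Further compounds**
F1 | step 7 | (2R)-5,7-bis(benzyloxy)-3-{(2R)-2-[3,5-bis(benzyloxy)-2-(1,3-dioxolan-2-yl)phenoxy]-2-[4-(benzyloxy)phenyl]ethylidene}-2-(4-methoxyphenyl)chroman-4-ol (alkene geometry as in 12, either C4 epimer) | COc1ccc([C@H]2Oc3cc(OCc4ccccc4)cc(OCc4ccccc4)c3C(O)/C2=C/[C@@H](Oc2cc(OCc3ccccc3)cc(OCc3ccccc3)c2C4OCCO4)c2ccc(OCc3ccccc3)cc2)cc1
F2 | step 6 | (1R,4S)-4-[3,5-bis(benzyloxy)-2-(1,3-dioxolan-2-yl)phenoxy]-4-[4-(benzyloxy)phenyl]-1-(4-methoxyphenyl)but-2-yn-1-ol | COc1ccc([C@@H](O)C#C[C@@H](Oc2cc(OCc3ccccc3)cc(OCc3ccccc3)c2C4OCCO4)c2ccc(OCc3ccccc3)cc2)cc1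
F3 | step 6 | 1,3-bis(benzyloxy)-5-fluorobenzene | Fc1cc(OCc2ccccc2)cc(OCc2ccccc2)c1
F4 | step 6 | 2,4-bis(benzyloxy)-6-fluorobenzaldehyde | O=Cc1c(F)cc(OCc2ccccc2)cc1OCc1ccccc1
F5 | step 5 | (4S)-4-[3,5-bis(benzyloxy)-2-(1,3-dioxolan-2-yl)phenoxy]-4-[4-(benzyloxy)phenyl]-1-(4-methoxyphenyl)but-2-yn-1-one | COc1ccc(C(=O)C#C[C@@H](Oc2cc(OCc3ccccc3)cc(OCc3ccccc3)c2C4OCCO4)c2ccc(OCc3ccccc3)cc2)cc1
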